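**Plan**

1. Cuts: (a) the bond between ring D and the enone β-carbon (Stille coupling; ring E arrives on a β-stannyl enone); (b) both bonds to C3 of ring C (C2–C3 and C3–C4), so that C3 and ring D leave as an aryldiazomethane and ring C contracts to a 2-aryl-benzofuran-3(2H)-one; (c) the C2–ring B bond (ketone α-arylation).
2. Forward: a purchased benzofuran-3(2H)-one (ring A plus a five-membered O-ring) receives ring B at C2, a one-carbon insertion expands the five-membered ring to ring C and brings in ring D, ring E with the enone is joined last, then all phenols are desilylated.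
3. Enabling feature: C2 carries O1 and ring B. In the five-membered ketone it is α to the C=O, so it racemises through the aromatic 3-hydroxybenzofuran enol and migrates readily; once C3 is inserted it is β to C4=O and configurationally fixed.
4. Stereochemistry: 2S from a dynamic kinetic resolution in the insertion (chiral Sc–pybox complex, migration with retention); 3R by equilibration to the 2,3-trans isomer; the E-alkene is carried in from the E-distannane.

Key step: step 5

Remark: ring A = benzo ring of the chromanone, B = 4-hydroxyphenyl on C2, C = pyranone, D = hydroxyphenyl on C3, E = 2,4-dihydroxyphenyl of the aryl ketone; TBS = tert-butyldimethylsilyl. Assumption: the pybox antipode that draws (R)-4 into the insertion (giving the 2S product) is fixed in a pilot run, and the route is written for that antipode.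

**Step 1**
Reactants: 1 4,6-dihydroxybenzofuran-3(2H)-one
Product: 2 4,6-bis(TBSO)benzofuran-3(2H)-one
Conditions: TBSCl (2.4 equiv), imidazole, DMF, 0 °C → rt
Reagents that add atoms: tert-butyldimethylsilyl chloride, CC(C)(C)[Si](C)(C)Cl
Why: Imidazole-mediated silylation of both phenols is a standard phenol protection and should leave the only weakly acidic C2 methylene untouched.

**Step 2**
Reactants: 2 4,6-bis(TBSO)benzofuran-3(2H)-one; 3 (4-bromophenoxy)(tert-butyl)dimethylsilane
Product: 4 rac-2-[4-(TBSO)phenyl]-4,6-bis(TBSO)benzofuran-3(2H)-one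
Conditions: Pd(OAc)2 (3 mol %), XPhos (6 mol %), K3PO4, toluene, 80 °C, argon
Reagents that add atoms: none
Why: Pd-catalysed ketone α-arylation with K3PO4 as a mild base that spares aryl silyl ethers should stop at monoarylation, because the enolate of 4 is more stabilised and more hindered than that of 2; the C2 stereocentre forms racemic and is deliberately left labile.

**Step 3**
Reactants: 5 2-hydroxy-5-iodobenzaldehyde
Product: 6 2-(TBSO)-5-iodobenzaldehyde
Conditions: TBSCl, imidazole, CH2Cl2, rt
Reagents that add atoms: tert-butyldimethylsilyl chloride, CC(C)(C)[Si](C)(C)Cl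
Why: Standard silylation of a phenol; the iodide, para to the oxygen and meta to the formyl group, is the later handle for the enone.

**Step 4**
Reactants: 6 2-(TBSO)-5-iodobenzaldehyde
Product: 8 [2-(TBSO)-5-iodophenyl]diazomethane, via hydrazone 7 (not isolated)
Conditions: N2H4·H2O (excess), EtOH, 0 °C; then MnO2, MgSO4, CH2Cl2, −20 → 0 °C, cold filtered solution used at once
Reagents that add atoms: hydrazine (as hydrate), NN
Why: Condensation to the hydrazone followed by dehydrogenation with MnO2 is the usual entry to non-stabilised aryldiazomethanes, which are kept cold and in solution.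

**Step 5**
Reactants: 4 rac-2-[4-(TBSO)phenyl]-4,6-bis(TBSO)benzofuran-3(2H)-one; 8 [2-(TBSO)-5-iodophenyl]diazomethane
Product: 10 (2S,3R)-5,7-bis(TBSO)-2-[4-(TBSO)phenyl]-3-[2-(TBSO)-5-iodophenyl]chroman-4-one, via diazonium betaine 9 (not isolated)
Conditions: Sc(OTf)3 (10 mol %), Ph-pybox (12 mol %, the antipode giving the 2S product), 2,6-lutidine (5 mol %), 4 Å MS, toluene, 8 (1.5 equiv) added slowly at −40 °C, then 0 °C
Reagents that add atoms: none
Why: Proposed new method: the diazo carbon of 8 adds to the Sc-bound C3 carbonyl of 4 to give betaine 9, in which the C2–C(carbonyl) bond shifts to the diazonium carbon as N2 leaves, so the inserted carbon becomes C3 of a chroman-4-one and the strained five-membered ketone grows to the six-membered ring C without any ring being closed. The closest known reaction type is the Sc(OTf)3-catalysed insertion of aryldiazomethanes into cyclic ketones (Büchner–Curtius–Schlotterbeck/Tiffeneau–Demjanov homologation), which is known in enantioselective form with chiral oxazoline ligands; new here is its use as a dynamic kinetic resolution of a ketone with a labile α-stereocentre. C2 migrates with retention, and since 4 should racemise through its aromatic 3-hydroxybenzofuran enolate (soft enolisation by Sc(OTf)3 and 2,6-lutidine) faster than it is consumed, the chiral Sc–pybox complex is expected to draw only (R)-4 into the insertion, whose C2 becomes the 2S centre that is no longer α to the ketone and therefore fixed. C3 is set under thermodynamic control, since Sc-mediated enolisation at 0 °C should funnel any cis isomer to the diequatorial 2,3-trans (3R) product. The step needs migration of C2 in preference to the aryl carbon of ring A: C2 is a benzylic, O1-bearing sp3 carbon of high migratory aptitude and its shift keeps ring A conjugated to the developing carbonyl, as in Lewis-acid insertions into benzo-fused ketones where the sp3 carbon moves. Slow addition of 8 at low temperature is meant to suppress O-alkylation of the enol of 4, and the less electrophilic, more hindered chromanone product should resist a second insertion.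

**Step 6**
Reactants: 11 2,4-dihydroxybenzoic acid
Product: 12 tert-butyldimethylsilyl 2,4-bis(TBSO)benzoate
Conditions: TBSCl (3.5 equiv), imidazole, DMF, rt → 40 °C
Reagents that add atoms: tert-butyldimethylsilyl chloride, CC(C)(C)[Si](C)(C)Cl
Why: Exhaustive silylation protects both phenols and turns the acid into a silyl ester that can be activated directly in the next step.

**Step 7**
Reactants: 12 tert-butyldimethylsilyl 2,4-bis(TBSO)benzoate
Product: 13 2,4-bis(TBSO)benzoyl chloride
Conditions: (COCl)2, DMF (cat.), CH2Cl2, 0 °C → rt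
Reagents that add atoms: oxalyl chloride, O=C(Cl)C(=O)Cl
Why: Vilsmeier-type conversion of a silyl ester into the acid chloride runs under neutral conditions, so the aryl silyl ethers should survive.

**Step 8**
Reactants: 13 2,4-bis(TBSO)benzoyl chloride; 14 (E)-1,2-bis(tributylstannyl)ethene
Product: 15 (E)-1-[2,4-bis(TBSO)phenyl]-3-(tributylstannyl)prop-2-en-1-one
Conditions: PdCl2(PPh3)2 (3 mol %), 14 (1.3 equiv), toluene, 60 °C
Reagents that add atoms: none
Why: Stille acylation of one C–Sn bond with retention of the E geometry; the remaining stannyl group, now conjugated to the ketone, is deactivated towards a second acylation.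

**Step 9**
Reactants: 10 (2S,3R)-5,7-bis(TBSO)-2-[4-(TBSO)phenyl]-3-[2-(TBSO)-5-iodophenyl]chroman-4-one; 15 (E)-1-[2,4-bis(TBSO)phenyl]-3-(tributylstannyl)prop-2-en-1-one
Product: 16 (2S,3R)-3-{5-[(E)-3-[2,4-bis(TBSO)phenyl]-3-oxoprop-1-enyl]-2-(TBSO)phenyl}-5,7-bis(TBSO)-2-[4-(TBSO)phenyl]chroman-4-one
Conditions: Pd2(dba)3 (2.5 mol %), AsPh3 (20 mol %), CuI (10 mol %), DMF, 45 °C
Reagents that add atoms: none
Why: Stille coupling of the aryl iodide with the β-stannyl enone is base-free (CuI-accelerated transmetalation), so it should install the E-chalcone without enolising C3 or opening ring C by retro-oxa-Michael reaction.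

**Step 10**
Reactants: 16 hexakis-TBS ether of the target
Product: 17 CNP0272156.2, (2S,3R)-3-{5-[(E)-3-(2,4-dihydroxyphenyl)-3-oxoprop-1-enyl]-2-hydroxyphenyl}-5,7-dihydroxy-2-(4-hydroxyphenyl)chroman-4-one
Conditions: HF·pyridine, pyridine, THF, 0 °C → rt
Reagents that add atoms: none
Why: Fluoride cleavage of the six aryl silyl ethers under mildly acidic HF·pyridine avoids free phenoxides, so neither ring opening at C2 nor cyclisation of the 2'-hydroxychalcone should occur, and C3 stays in its thermodynamic trans arrangement.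

**Compound list**

1 | 4,6-dihydroxybenzofuran-3(2H)-one | O=C1COc2cc(O)cc(O)c12 | starting material
2 | 4,6-bis(TBSO)benzofuran-3(2H)-one | O=C1COc2cc(O[Si](C)(C)C(C)(C)C)cc(O[Si](C)(C)C(C)(C)C)c12 | intermediate
3 | (4-bromophenoxy)(tert-butyl)dimethylsilane | Brc1ccc(O[Si](C)(C)C(C)(C)C)cc1 | starting material
4 | rac-2-[4-(TBSO)phenyl]-4,6-bis(TBSO)benzofuran-3(2H)-one (C2 labile) | O=C1C(c2ccc(O[Si](C)(C)C(C)(C)C)cc2)Oc2cc(O[Si](C)(C)C(C)(C)C)cc(O[Si](C)(C)C(C)(C)C)c12 | intermediate
5 | 2-hydroxy-5-iodobenzaldehyde | O=Cc1cc(I)ccc1O | starting material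
6 | 2-(TBSO)-5-iodobenzaldehyde | O=Cc1cc(I)ccc1O[Si](C)(C)C(C)(C)C | intermediate
7 | (E)-hydrazone of 6 | N/N=C/c1cc(I)ccc1O[Si](C)(C)C(C)(C)C | intermediate
8 | [2-(TBSO)-5-iodophenyl]diazomethane | [N-]=[N+]=Cc1cc(I)ccc1O[Si](C)(C)C(C)(C)C | intermediate
9 | diazonium betaine from (R)-4 and 8 (carbinol and diazonium carbons undefined) | N#[N+]C(c1cc(I)ccc1O[Si](C)(C)C(C)(C)C)C2([O-])c3c(O[Si](C)(C)C(C)(C)C)cc(O[Si](C)(C)C(C)(C)C)cc3O[C@@H]2c2ccc(O[Si](C)(C)C(C)(C)C)cc2 | intermediate
10 | (2S,3R)-5,7-bis(TBSO)-2-[4-(TBSO)phenyl]-3-[2-(TBSO)-5-iodophenyl]chroman-4-one | Ic1ccc(O[Si](C)(C)C(C)(C)C)c([C@H]2C(=O)c3c(O[Si](C)(C)C(C)(C)C)cc(O[Si](C)(C)C(C)(C)C)cc3O[C@@H]2c2ccc(O[Si](C)(C)C(C)(C)C)cc2)c1 | intermediate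
11 | 2,4-dihydroxybenzoic acid | O=C(O)c1ccc(O)cc1O | starting material
12 | tert-butyldimethylsilyl 2,4-bis(TBSO)benzoate | CC(C)(C)[Si](C)(C)OC(=O)c1ccc(O[Si](C)(C)C(C)(C)C)cc1O[Si](C)(C)C(C)(C)C | intermediate
13 | 2,4-bis(TBSO)benzoyl chloride | O=C(Cl)c1ccc(O[Si](C)(C)C(C)(C)C)cc1O[Si](C)(C)C(C)(C)C | intermediate
14 | (E)-1,2-bis(tributylstannyl)ethene | CCCC[Sn](CCCC)(CCCC)/C=C/[Sn](CCCC)(CCCC)CCCC | starting material
15 | (E)-1-[2,4-bis(TBSO)phenyl]-3-(tributylstannyl)prop-2-en-1-one | O=C(/C=C/[Sn](CCCC)(CCCC)CCCC)c1ccc(O[Si](C)(C)C(C)(C)C)cc1O[Si](C)(C)C(C)(C)C | intermediate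
16 | hexakis-TBS ether of the target, (2S,3R), E | O=C(/C=C/c1ccc(O[Si](C)(C)C(C)(C)C)c([C@H]2C(=O)c3c(O[Si](C)(C)C(C)(C)C)cc(O[Si](C)(C)C(C)(C)C)cc3O[C@@H]2c2ccc(O[Si](C)(C)C(C)(C)C)cc2)c1)c1ccc(O[Si](C)(C)C(C)(C)C)cc1O[Si](C)(C)C(C)(C)C | intermediate
17 | CNP0272156.2 | O=C(/C=C/c1ccc(O)c([C@H]2C(=O)c3c(O)cc(O)cc3O[C@@H]2c2ccc(O)cc2)c1)c1ccc(O)cc1O | target

Total step count: 10. Longest linear sequence: 5 steps (steps 3, 4, 5, 9, 10; the branches from 1 and from 11 are equally long).

**Steps most likely to fail**

1. Step 5 (the proposed new method). The process at risk is the dynamic resolution: racemisation of 4 may lag behind the insertion, or the catalyst may discriminate poorly between the enantiomers of 4, so that C2 is formed with low enantiomeric purity. (Migration of the ring A aryl carbon in place of C2, giving a chroman-3-one, is the other conceivable failure; the Why line argues against it, and this fallback would not cure it.) The fallback sets out from 4 and 8 and uses the known ligand-free insertion: Sc(OTf)3 (10 mol %) in toluene at −78 → 0 °C should give the racemic trans-chromanone F1. This is resolved by preparative HPLC on a chiral stationary phase (amylose tris(3,5-dimethylphenylcarbamate)), and the 2S,3R enantiomer rejoins the route at 10.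

2. Step 9. The process at risk is slow transmetalation of the acceptor-substituted vinylstannane, which would let protodestannylation and homocoupling of 15 take over. The fallback sets out from 10 and from 13 and swaps the coupling for an olefin metathesis. Stille coupling of 10 with tributyl(vinyl)stannane (Pd2(dba)3, AsPh3, CuI, DMF, 45 °C) should give the styrene F2. Stille acylation of tributyl(vinyl)stannane with 13 (PdCl2(PPh3)2, toluene, 60 °C) should give the aryl vinyl ketone F3. Cross-metathesis of F2 with F3 (second-generation Hoveyda–Grubbs catalyst, CH2Cl2, 40 °C) is expected to give the E-enone and comes back to the route at 16.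

3. Step 4. The processes at risk are loss of the aryl silyl ether to hydrazine (the ortho-formyl group activates it), azine formation, and decomposition of the diazoalkane on the oxidant. The fallback sets out from 6 and uses the Bamford–Stevens route. Condensation with p-toluenesulfonohydrazide (MeOH, rt) should give the tosylhydrazone F4. Deprotonation with NaH (THF, 0 °C) gives the sodium salt F5. Fragmentation of F5 at 40 °C with benzyltriethylammonium chloride as phase-transfer catalyst in toluene releases the diazoalkane and comes back to the route at 8.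

**Further compounds**

F1 | step 5 | racemic trans-5,7-bis(TBSO)-2-[4-(TBSO)phenyl]-3-[2-(TBSO)-5-iodophenyl]chroman-4-one (both enantiomers) | Ic1ccc(O[Si](C)(C)C(C)(C)C)c([C@H]2C(=O)c3c(O[Si](C)(C)C(C)(C)C)cc(O[Si](C)(C)C(C)(C)C)cc3O[C@@H]2c2ccc(O[Si](C)(C)C(C)(C)C)cc2)c1.Ic1ccc(O[Si](C)(C)C(C)(C)C)c([C@@H]2C(=O)c3c(O[Si](C)(C)C(C)(C)C)cc(O[Si](C)(C)C(C)(C)C)cc3O[C@H]2c2ccc(O[Si](C)(C)C(C)(C)C)cc2)c1
F2 | step 9 | (2S,3R)-5,7-bis(TBSO)-2-[4-(TBSO)phenyl]-3-[2-(TBSO)-5-vinylphenyl]chroman-4-one | C=Cc1ccc(O[Si](C)(C)C(C)(C)C)c([C@H]2C(=O)c3c(O[Si](C)(C)C(C)(C)C)cc(O[Si](C)(C)C(C)(C)C)cc3O[C@@H]2c2ccc(O[Si](C)(C)C(C)(C)C)cc2)c1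
F3 | step 9 | 1-[2,4-bis(TBSO)phenyl]prop-2-en-1-one | C=CC(=O)c1ccc(O[Si](C)(C)C(C)(C)C)cc1O[Si](C)(C)C(C)(C)C
F4 | step 4 | (E)-N'-[2-(TBSO)-5-iodobenzylidene]-4-methylbenzenesulfonohydrazide | Cc1ccc(cc1)S(=O)(=O)N/N=C/c1cc(I)ccc1O[Si](C)(C)C(C)(C)C
F5 | step 4 | sodium salt of F4 | Cc1ccc(cc1)S(=O)(=O)[N-]/N=C/c1cc(I)ccc1O[Si](C)(C)C(C)(C)C.[Na+]
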